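## The problem

Compound 14 is a 2-arylbenzofuran. Ring A (the benzo ring) carries a free hydroxyl at C6 and a prenyl group at C5, the furan carries a methoxy group at C3, and ring B at C2 is a 3-hydroxy-4-methoxyphenyl group. There is no stereocentre, so the task is one of regiochemistry and functional-group tolerance. Three placements must be unambiguous: the prenyl group at C5 and not at C7 (the carbon between the two ring-A oxygens), the methyl group on the C3 oxygen and not on a phenol, and ring B on C2. The prenyl group excludes hydrogenolysis and, with the adjacent C6 hydroxyl, closes to a dimethylchroman under strong acid. The 3-methoxybenzofuran is an electron-rich enol ether that tolerates neither acid nor oxidants well, so both phenols need masks that leave under neutral, non-reducing conditions. The handle is the C2=C3 bond: C3 bears OMe and ring A, C2 bears ring B and O1, and O1 sits on ring A ortho to C3a. Read as a carbonyl olefination, C2 is the carbonyl carbon of an isovanillate aryl ester and C3 is an α-methoxybenzyl ylide carbon, and the two are ortho neighbours on ring A, exactly the 2-oxygen and the formyl carbon of a salicylaldehyde.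

## Retrosynthesis

**O–Si bonds, 14 to 13.** Both phenols stay masked as tert-butyldimethylsilyl ethers until the end, so the last step cleaves two O–Si bonds with fluoride. Silyl is preferred to methoxymethyl (itself an acetal, it would ionise in the phosphonium-forming step and needs acid for removal), to benzyl (hydrogenolysis would reduce the prenyl alkene) and to acyl (a second ester in the key step). Compound 13 is no simpler in skeleton; the forward step only has to spare the enol ether and the alkene.

**C2=C3 bond, 13 to 11 through ylide 12.** The neighbouring cuts are all weaker. Cutting O1–C2 needs an α-methoxy ketone and an acid cyclodehydration. Cutting the C3–O(methyl) bond needs O-methylation of a benzofuran-3-one whose C2 is benzylic and acidic. Cutting C2–aryl needs a metallated or halogenated 3-methoxybenzofuran. The Wittig cut alone delivers the aromatic furan, the methyl ether and ring B in one event, and it opens the heterocycle into two benzene rings joined by an ester. The forward step asks that C–H deprotonation of 11 to 12 outrun attack at the ester and at the O,P-acetal carbon, and that the betaine lose phosphorus as its oxide.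

**C–P bond, 11 to 9 and 10, then 9 to 8.** The α-methoxybenzyl phosphonium salt 11 is the adduct of triphenylphosphine 10 with the oxocarbenium ion of dimethyl acetal 9, which comes from aldehyde 8. The ester is installed before the acetal because an acetal ortho to a free phenol would not survive. The acetal is made under aprotic conditions so that no free alcohol meets the activated aryl ester. The forward steps ask for ionisation without Brønsted acid, so that the silyl ethers and the prenyl group are untouched.

**Aryl–prenyl bond, 8 to 6 and 7.** The C5–CH2 bond is made by cross-coupling of aryl bromide 6 with prenylstannane 7. The alternative, electrophilic prenylation of the free resorcinol aldehyde, gives C3, C5 and O-alkylated mixtures and chroman by-products. The bromine fixes the site beyond doubt. The forward reaction must transfer the prenyl group through its unsubstituted terminus under neutral conditions that spare aldehyde, aryl ester and silyl ethers.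

**Ester C–O bond, 6 to 5 and 3.** This is the convergent union of ring A (phenol 5) and ring B (acid 3). Carbodiimide activation avoids an acid chloride and free hydrogen chloride near the silyl ethers. Both partners are one step from purchased materials.

**O–Si bonds, 5 to 4 and 3 to 1 through 2.** In 4 the 2-hydroxyl is hydrogen-bonded to the formyl group, so one equivalent of silyl chloride goes to the 4-hydroxyl. Acid 1 is silylated twice to 2, and the labile silyl ester is hydrolysed on work-up to give 3.

## Roads not taken

**Alternative 1:** A sulfur-ylide [4+1] annulation cuts C2–C3 and O1–C2, so that C2 is the benzylic carbon of a ring-B sulfonium salt.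
- Forward step: base converts sulfonium salt A2 into its ylide, which adds to the formyl carbon of salicylaldehyde A1; the ortho phenoxide then displaces the sulfide at the benzylic carbon and gives dihydrobenzofuranol A3.
- Merits: it is convergent, forms two bonds at once, uses the aldehyde as it stands and needs no ester, acetal or moisture-sensitive phosphonium salt. In operational simplicity of the ring-forming step it is better than the chosen plan.
- Weak points: A3 is at the wrong oxidation level. Oxidation of the C3 carbinol, O-methylation of an enol whose C2 is benzylic (C-methylation competes) and removal of the methoxymethyl groups with acid beside the prenyl group and the enol ether are still to come. The betaine may also close to the epoxide before the phenoxide substitutes, which leaves an endo-mode epoxide opening as the real ring closure.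
- Comparison: the chosen plan sets against the simpler key step the fact that its furan arrives aromatic with the methoxy group in place, so one fluoride step follows the ring closure against three here, and the total is about two steps shorter.

**Alternative 2:** A palladium domino cuts C3–C3a and O1–C7a.
- Forward step: the enolate of methoxymethyl ketone A4 is C-arylated at the iodide carbon of dihaloarene A5, and the new enolate oxygen is then arylated at the bromide carbon, giving A6, the bis(methoxymethyl) ether of 14.
- Merits: it is the most convergent of the four plans, has the methoxy group in place, needs one deprotection after the key step like the chosen plan, and produces no stoichiometric phosphorus waste. Counted from the two fragments it is shorter.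
- Weak points: A5 needs two different halogens placed next to a prenyl group and an oxygen, which costs several regiocontrolled steps, and electrophilic halogenation beside a prenyl alkene is itself delicate. The regiochemistry rests only on iodide reacting before bromide; the reverse order gives the isomer with the ring-A substituents exchanged. The second stage is a C–O reductive elimination from a hindered, fully substituted enolate at high temperature with strong base, where palladium hydride isomerisation of the prenyl group is a risk. Those conditions exclude silyl masks, so the final deprotection needs acid.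
- Comparison: the chosen plan sets against the higher convergence a regiochemistry fixed by the salicylaldehyde oxygen pattern, classical polar chemistry at the ring-forming stage and a fluoride deprotection.

**Alternative 3:** A carbonylative closure cuts C3a–C3 and C3–C2, so that carbon monoxide A9 becomes C3.
- Forward step: zerovalent palladium inserts into the aryl iodide of A7, takes up A9 and couples the acyl group with the tethered α-aryloxybenzylstannane to give benzofuranone A8.
- Merits: the O1–C2 ether link is in place before the metal step, the tether helps a slow transmetalation, and no activated aryl ester or phosphonium salt is handled.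
- Weak points: A7 is a secondary benzylic α-oxy stannane that is hard to make and transfers slowly, so protodestannylation competes. A8 is again at the ketone level and must be O-methylated against C-methylation at an acidic, air-sensitive C2, then deprotected with acid. Tin and A9 are both toxic.
- Comparison: it is not better than the chosen plan in any respect beyond avoiding the ester and the salt, and it is the longest of the four.

Key step: step 7

Remark on the chemistry: 14 has no stereocentre; the single stereocentre of 11 is racemic and is destroyed in step 7. Compounds 4 and 7 are taken as purchased materials.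

## Route

Step 1
Reactants: 1 isovanillic acid (3-hydroxy-4-methoxybenzoic acid)
Product: 3 3-(tert-butyldimethylsilyloxy)-4-methoxybenzoic acid, via bis-silylated ester 2 (not isolated)
Conditions: TBSCl (2.5 equiv), imidazole, DMF, rt; then AcOH–THF–H2O (3:1:1), rt
Reagents that add atoms: tert-butyldimethylsilyl chloride, CC(C)(C)[Si](C)(C)Cl
Why: O-silylation of phenol and acid followed by selective hydrolysis of the far more labile silyl ester of 2; the aryl silyl ether is stable to dilute acetic acid at room temperature.

Step 2
Reactants: 4 5-bromo-2,4-dihydroxybenzaldehyde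
Product: 5 5-bromo-4-(tert-butyldimethylsilyloxy)-2-hydroxybenzaldehyde
Conditions: TBSCl (1.05 equiv), imidazole, CH2Cl2, 0 °C
Reagents that add atoms: tert-butyldimethylsilyl chloride, CC(C)(C)[Si](C)(C)Cl
Why: Regioselective O-silylation; the 2-hydroxyl is tied up in a hydrogen bond to the formyl group, whereas the 4-hydroxyl, acidified by the ortho bromine and the para formyl group, reacts first with one equivalent of reagent.

Step 3
Reactants: 5 5-bromo-4-(tert-butyldimethylsilyloxy)-2-hydroxybenzaldehyde; 3 3-(tert-butyldimethylsilyloxy)-4-methoxybenzoic acid
Product: 6 4-bromo-5-(tert-butyldimethylsilyloxy)-2-formylphenyl 3-(tert-butyldimethylsilyloxy)-4-methoxybenzoate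
Conditions: DCC (1.2 equiv), DMAP (0.1 equiv), CH2Cl2, 0 °C to rt
Reagents that add atoms: none
Why: Steglich esterification; the carbodiimide activates 3 and DMAP relays the acyl group to the phenoxide of 5, while aldehyde, aryl bromide and silyl ethers are inert under these neutral conditions.

Step 4
Reactants: 6 4-bromo-5-(tert-butyldimethylsilyloxy)-2-formylphenyl 3-(tert-butyldimethylsilyloxy)-4-methoxybenzoate; 7 tributyl(3-methylbut-2-enyl)stannane
Product: 8 5-(tert-butyldimethylsilyloxy)-2-formyl-4-(3-methylbut-2-enyl)phenyl 3-(tert-butyldimethylsilyloxy)-4-methoxybenzoate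
Conditions: Pd(PPh3)4 (5 mol %), toluene, 100 °C, degassed
Reagents that add atoms: none
Why: Stille coupling; zerovalent palladium inserts into the C–Br bond, the allyl group is transferred from tin and reductive elimination from the prenyl-palladium intermediate occurs at the unsubstituted terminus to give the linear prenyl arene. The base-free medium spares aldehyde, aryl ester and silyl ethers, and toluene is used so that no amine impurity meets the ester.

Step 5
Reactants: 8 5-(tert-butyldimethylsilyloxy)-2-formyl-4-(3-methylbut-2-enyl)phenyl 3-(tert-butyldimethylsilyloxy)-4-methoxybenzoate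
Product: 9 5-(tert-butyldimethylsilyloxy)-2-(dimethoxymethyl)-4-(3-methylbut-2-enyl)phenyl 3-(tert-butyldimethylsilyloxy)-4-methoxybenzoate
Conditions: MeOSiMe3 (3 equiv), TMSOTf (5 mol %), CH2Cl2, –78 to –20 °C; pyridine quench
Reagents that add atoms: methoxytrimethylsilane, CO[Si](C)(C)C
Why: Noyori acetalisation, driven by formation of the disiloxane; the medium holds neither free alcohol nor a free hemiacetal hydroxyl, so transesterification of the aryl ester and acyl migration to the benzylic oxygen are avoided.

Step 6
Reactants: 9 5-(tert-butyldimethylsilyloxy)-2-(dimethoxymethyl)-4-(3-methylbut-2-enyl)phenyl 3-(tert-butyldimethylsilyloxy)-4-methoxybenzoate; 10 triphenylphosphine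
Product: 11 {[4-(tert-butyldimethylsilyloxy)-2-{[3-(tert-butyldimethylsilyloxy)-4-methoxybenzoyl]oxy}-5-(3-methylbut-2-enyl)phenyl](methoxy)methyl}triphenylphosphonium trifluoromethanesulfonate (racemic)
Conditions: PPh3 (1.1 equiv), TMSOTf (1.0 equiv), CH2Cl2, 0 °C; evaporation, trituration with dry Et2O–pentane, no aqueous work-up
Reagents that add atoms: trimethylsilyl trifluoromethanesulfonate, C[Si](C)(C)OS(=O)(=O)C(F)(F)F (supplies the counter-ion)
Why: Conversion of an acetal into an α-alkoxyalkylphosphonium salt; the silyl triflate removes one methoxy group, the aryl(methoxy)carbenium ion is stabilised by the para silyloxy group and is captured at carbon by the phosphine. Excess phosphine buffers any triflic acid, and the new stereocentre is racemic and of no consequence.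

Step 7
Reactants: 11 {[4-(tert-butyldimethylsilyloxy)-2-{[3-(tert-butyldimethylsilyloxy)-4-methoxybenzoyl]oxy}-5-(3-methylbut-2-enyl)phenyl](methoxy)methyl}triphenylphosphonium trifluoromethanesulfonate
Product: 13 6-(tert-butyldimethylsilyloxy)-2-[3-(tert-butyldimethylsilyloxy)-4-methoxyphenyl]-3-methoxy-5-(3-methylbut-2-enyl)benzofuran, via α-methoxybenzyl ylide 12 (not isolated)
Conditions: KN(SiMe3)2 (1.05 equiv), THF, –78 °C to rt
Reagents that add atoms: none
Why: Intramolecular Wittig olefination of an aryl ester: KN(SiMe3)2 removes the benzylic proton of 11 at –78 °C and gives the semi-stabilised α-methoxybenzyl ylide 12. The ylide carbon (future C3) adds to the carbonyl carbon of the ortho isovanillate ester (future C2) in a 5-exo-trig closure, and the oxaphosphetane that follows collapses to triphenylphosphine oxide and the C2=C3 bond, so ring closure and aromatisation of the furan are one event. The closest known reactions are the ester Wittig closures of ortho-acyloxybenzyl ylides to 2-aryl- and 2,3-disubstituted benzofurans and the carbonyl olefinations of α-alkoxybenzyl ylides to enol ethers; this step joins the two. No stereocentre is formed, and the racemic centre of 11 disappears. Two chemoselectivities are needed: C–H deprotonation must outrun substitution at the O,P-acetal carbon and attack on the ester, which a hindered amide base at low temperature secures, and olefination must outrun acyl transfer. The latter is secured by the substrate: the ylide carbon has no second hydrogen, so a C-acylated phosphonium with an ortho phenoxide cannot drain into a stabilised keto ylide and can only re-close to the same betaine. The aryl ester is an activated electrophile held ortho to the ylide, the gain in furan aromaticity drives loss of the phosphine oxide, and the silyl ethers and the prenyl group are inert to the base.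

Step 8
Reactants: 13 6-(tert-butyldimethylsilyloxy)-2-[3-(tert-butyldimethylsilyloxy)-4-methoxyphenyl]-3-methoxy-5-(3-methylbut-2-enyl)benzofuran
Product: 14 2-(3-hydroxy-4-methoxyphenyl)-3-methoxy-5-(3-methylbut-2-enyl)benzofuran-6-ol (CNP0278880.0)
Conditions: Bu4NF (2.4 equiv), AcOH (2.4 equiv), THF, 0 °C
Reagents that add atoms: none
Why: Fluoride-induced cleavage of two aryl silyl ethers; buffering with acetic acid keeps the medium near neutral, so the enol ether, the prenyl alkene and the liberated phenols are not exposed to strong base or acid.

## Compound list

1 | isovanillic acid (3-hydroxy-4-methoxybenzoic acid) | COc1ccc(C(=O)O)cc1O | starting material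
2 | tert-butyldimethylsilyl 3-(tert-butyldimethylsilyloxy)-4-methoxybenzoate | COc1ccc(C(=O)O[Si](C)(C)C(C)(C)C)cc1O[Si](C)(C)C(C)(C)C | intermediate
3 | 3-(tert-butyldimethylsilyloxy)-4-methoxybenzoic acid | COc1ccc(C(=O)O)cc1O[Si](C)(C)C(C)(C)C | intermediate
4 | 5-bromo-2,4-dihydroxybenzaldehyde | O=Cc1cc(Br)c(O)cc1O | starting material
5 | 5-bromo-4-(tert-butyldimethylsilyloxy)-2-hydroxybenzaldehyde | O=Cc1cc(Br)c(O[Si](C)(C)C(C)(C)C)cc1O | intermediate
6 | 4-bromo-5-(tert-butyldimethylsilyloxy)-2-formylphenyl 3-(tert-butyldimethylsilyloxy)-4-methoxybenzoate | COc1ccc(C(=O)Oc2cc(O[Si](C)(C)C(C)(C)C)c(Br)cc2C=O)cc1O[Si](C)(C)C(C)(C)C | intermediate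
7 | tributyl(3-methylbut-2-enyl)stannane | CCCC[Sn](CCCC)(CCCC)CC=C(C)C | starting material
8 | 5-(tert-butyldimethylsilyloxy)-2-formyl-4-(3-methylbut-2-enyl)phenyl 3-(tert-butyldimethylsilyloxy)-4-methoxybenzoate | COc1ccc(C(=O)Oc2cc(O[Si](C)(C)C(C)(C)C)c(CC=C(C)C)cc2C=O)cc1O[Si](C)(C)C(C)(C)C | intermediate
9 | 5-(tert-butyldimethylsilyloxy)-2-(dimethoxymethyl)-4-(3-methylbut-2-enyl)phenyl 3-(tert-butyldimethylsilyloxy)-4-methoxybenzoate | COc1ccc(C(=O)Oc2cc(O[Si](C)(C)C(C)(C)C)c(CC=C(C)C)cc2C(OC)OC)cc1O[Si](C)(C)C(C)(C)C | intermediate
10 | triphenylphosphine | c1ccc(P(c2ccccc2)c2ccccc2)cc1 | starting material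
11 | {[4-(tert-butyldimethylsilyloxy)-2-{[3-(tert-butyldimethylsilyloxy)-4-methoxybenzoyl]oxy}-5-(3-methylbut-2-enyl)phenyl](methoxy)methyl}triphenylphosphonium trifluoromethanesulfonate, racemic | COC(c1cc(CC=C(C)C)c(O[Si](C)(C)C(C)(C)C)cc1OC(=O)c1ccc(OC)c(O[Si](C)(C)C(C)(C)C)c1)[P+](c1ccccc1)(c1ccccc1)c1ccccc1.[O-]S(=O)(=O)C(F)(F)F | intermediate
12 | {[4-(tert-butyldimethylsilyloxy)-2-{[3-(tert-butyldimethylsilyloxy)-4-methoxybenzoyl]oxy}-5-(3-methylbut-2-enyl)phenyl](methoxy)methylidene}triphenylphosphorane (ylide, not isolated) | COC(c1cc(CC=C(C)C)c(O[Si](C)(C)C(C)(C)C)cc1OC(=O)c1ccc(OC)c(O[Si](C)(C)C(C)(C)C)c1)=P(c1ccccc1)(c1ccccc1)c1ccccc1 | intermediate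
13 | 6-(tert-butyldimethylsilyloxy)-2-[3-(tert-butyldimethylsilyloxy)-4-methoxyphenyl]-3-methoxy-5-(3-methylbut-2-enyl)benzofuran | COc1ccc(-c2oc3cc(O[Si](C)(C)C(C)(C)C)c(CC=C(C)C)cc3c2OC)cc1O[Si](C)(C)C(C)(C)C | intermediate
14 | 2-(3-hydroxy-4-methoxyphenyl)-3-methoxy-5-(3-methylbut-2-enyl)benzofuran-6-ol | COc1ccc(-c2oc3cc(O)c(CC=C(C)C)cc3c2OC)cc1O | target

## Step count and risks

Total step count: 8. Longest linear sequence: 7 steps (4 to 14, steps 2 to 8); step 1 runs in parallel.

**Step 7 (key step).**
- What may go wrong: ionisation of the O,P-acetal with loss of the phosphine, or attack of the base on the activated ester, may compete with C–H deprotonation. The α-alkoxy ylide may also lose phosphine thermally before it cyclises, or the betaine may stall after acyl transfer.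
- Fallback, from 9 to 13: a Horner–Wittig closure in place of the ylide. Acetal 9 is treated with chlorodiphenylphosphine (Arbuzov-type exchange of one methoxy group) to give 5-(tert-butyldimethylsilyloxy)-2-[(diphenylphosphoryl)(methoxy)methyl]-4-(3-methylbut-2-enyl)phenyl 3-(tert-butyldimethylsilyloxy)-4-methoxybenzoate F1. Deprotonation of F1 with KN(SiMe3)2 in THF gives a neutral phosphine-oxide carbanion that cannot ionise or shed phosphine. It acylates at the ortho ester, the freed phenoxide re-closes onto the ketone, and the potassium alkoxide eliminates diphenylphosphinate to give 13.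

**Step 6.**
- What may go wrong: the O,P-acetal forms reversibly and may revert to 8 through hydrolysis during handling. The silyl triflate may exchange an aryl silyl ether, or adventitious triflic acid may protonate the prenyl alkene.
- Fallback, from 9 to 12: the C–P bond is made by displacement on a covalent chloride without any silyl triflate. Acetal 9 with acetyl chloride and catalytic ZnBr2 gives 5-(tert-butyldimethylsilyloxy)-2-[chloro(methoxy)methyl]-4-(3-methylbut-2-enyl)phenyl 3-(tert-butyldimethylsilyloxy)-4-methoxybenzoate F2. Triphenylphosphine 10 in CH2Cl2 converts F2 into {[4-(tert-butyldimethylsilyloxy)-2-{[3-(tert-butyldimethylsilyloxy)-4-methoxybenzoyl]oxy}-5-(3-methylbut-2-enyl)phenyl](methoxy)methyl}triphenylphosphonium chloride F3. Deprotonation of F3 with KN(SiMe3)2 gives the same ylide 12.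

**Step 4.**
- What may go wrong: oxidative addition into an electron-rich C–Br bond flanked by a silyloxy group may be slow. Allyl transfer may lose regiocontrol and couple through the substituted terminus, and the stannane may be protodestannylated.
- Fallback, from 6 to 8: allylation followed by olefin cross-metathesis, which removes the regiochemical question. Stille coupling of 6 with allyltributylstannane under the same catalyst gives 4-allyl-5-(tert-butyldimethylsilyloxy)-2-formylphenyl 3-(tert-butyldimethylsilyloxy)-4-methoxybenzoate F4. Cross-metathesis of F4 with excess 2-methylbut-2-ene and the second-generation Grubbs catalyst in CH2Cl2 at 40 °C gives 8.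

**Step 3.**
- What may go wrong: the hydrogen-bonded, electron-poor phenol of 5 is a slow acyl acceptor, so the O-acylisourea may rearrange to the unreactive N-acylurea.
- Fallback, from 3 to 6: a preformed acid chloride in place of carbodiimide activation. Acid 3 with 1-chloro-N,N,2-trimethylprop-1-en-1-amine (the Ghosez reagent) in CH2Cl2 gives, without release of hydrogen chloride, 3-(tert-butyldimethylsilyloxy)-4-methoxybenzoyl chloride F5. Acylation of 5 with F5, triethylamine and catalytic DMAP gives 6.

## Further compounds

F1 | step 7 | 5-(tert-butyldimethylsilyloxy)-2-[(diphenylphosphoryl)(methoxy)methyl]-4-(3-methylbut-2-enyl)phenyl 3-(tert-butyldimethylsilyloxy)-4-methoxybenzoate (racemic) | COC(c1cc(CC=C(C)C)c(O[Si](C)(C)C(C)(C)C)cc1OC(=O)c1ccc(OC)c(O[Si](C)(C)C(C)(C)C)c1)P(=O)(c1ccccc1)c1ccccc1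
F2 | step 6 | 5-(tert-butyldimethylsilyloxy)-2-[chloro(methoxy)methyl]-4-(3-methylbut-2-enyl)phenyl 3-(tert-butyldimethylsilyloxy)-4-methoxybenzoate (racemic) | COC(Cl)c1cc(CC=C(C)C)c(O[Si](C)(C)C(C)(C)C)cc1OC(=O)c1ccc(OC)c(O[Si](C)(C)C(C)(C)C)c1
F3 | step 6 | {[4-(tert-butyldimethylsilyloxy)-2-{[3-(tert-butyldimethylsilyloxy)-4-methoxybenzoyl]oxy}-5-(3-methylbut-2-enyl)phenyl](methoxy)methyl}triphenylphosphonium chloride (racemic) | COC(c1cc(CC=C(C)C)c(O[Si](C)(C)C(C)(C)C)cc1OC(=O)c1ccc(OC)c(O[Si](C)(C)C(C)(C)C)c1)[P+](c1ccccc1)(c1ccccc1)c1ccccc1.[Cl-]
F4 | step 4 | 4-allyl-5-(tert-butyldimethylsilyloxy)-2-formylphenyl 3-(tert-butyldimethylsilyloxy)-4-methoxybenzoate | COc1ccc(C(=O)Oc2cc(O[Si](C)(C)C(C)(C)C)c(CC=C)cc2C=O)cc1O[Si](C)(C)C(C)(C)C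
F5 | step 3 | 3-(tert-butyldimethylsilyloxy)-4-methoxybenzoyl chloride | COc1ccc(C(=O)Cl)cc1O[Si](C)(C)C(C)(C)C
A1 | alternative 1 | 2-hydroxy-4-(methoxymethoxy)-5-(3-methylbut-2-enyl)benzaldehyde | COCOc1cc(O)c(C=O)cc1CC=C(C)C
A2 | alternative 1 | [4-methoxy-3-(methoxymethoxy)benzyl]dimethylsulfonium tetrafluoroborate | COCOc1cc(C[S+](C)C)ccc1OC.F[B-](F)(F)F
A3 | alternative 1 | trans-2-[4-methoxy-3-(methoxymethoxy)phenyl]-6-(methoxymethoxy)-5-(3-methylbut-2-enyl)-2,3-dihydrobenzofuran-3-ol (racemic, one enantiomer drawn) | O[C@@H]1c2cc(CC=C(C)C)c(OCOC)cc2O[C@H]1c1ccc(OC)c(OCOC)c1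
A4 | alternative 2 | 2-methoxy-1-[4-methoxy-3-(methoxymethoxy)phenyl]ethanone | COCC(=O)c1ccc(OC)c(OCOC)c1
A5 | alternative 2 | 1-bromo-2-iodo-5-(methoxymethoxy)-4-(3-methylbut-2-enyl)benzene | COCOc1cc(Br)c(I)cc1CC=C(C)C
A6 | alternative 2 | 3-methoxy-2-[4-methoxy-3-(methoxymethoxy)phenyl]-6-(methoxymethoxy)-5-(3-methylbut-2-enyl)benzofuran | COCOc1cc2oc(-c3ccc(OC)c(OCOC)c3)c(OC)c2cc1CC=C(C)C
A7 | alternative 3 | tributyl{[2-iodo-5-(methoxymethoxy)-4-(3-methylbut-2-enyl)phenoxy][4-methoxy-3-(methoxymethoxy)phenyl]methyl}stannane (racemic) | CCCC[Sn](CCCC)(CCCC)C(Oc1cc(OCOC)c(CC=C(C)C)cc1I)c1ccc(OC)c(OCOC)c1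
A8 | alternative 3 | 2-[4-methoxy-3-(methoxymethoxy)phenyl]-6-(methoxymethoxy)-5-(3-methylbut-2-enyl)benzofuran-3(2H)-one (racemic) | COCOc1cc2c(cc1CC=C(C)C)C(=O)C(c1ccc(OC)c(OCOC)c1)O2
A9 | alternative 3 | carbon monoxide | [C-]#[O+]
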